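The route rests on disconnecting the bond between the exocyclic benzylidene CH on C5 of the furanone (tetronic acid) ring and C1 of the epoxyprenylated phenol ring. Because that CH sits on an enol-ester carbon (ring O1–C5, with C4 as a latent ester carbon), it is the terminal carbon of an α-acyloxyacrylate, so a Mizoroki–Heck arylation joins the two halves and sets the Z geometry in one operation. Its precursors are the aryl bromide that already carries the (R)-epoxide and methyl 2-(chromanylacetoxy)acrylate, the furanone ring in open form; a Dieckmann closure of C3–C4 then folds it and buffered fluoride frees the phenols.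

Key step: step 7

Assumption: the free phenol next to the epoxide in the target is taken to be isolable when kept cold, dilute and close to neutral, and the D-fructose-derived Shi ketone is taken to deliver the (R)-oxirane on this prenyl arene; the five starting materials are taken as commercial.

Step 1
Reactants: 1 4-bromophenol; 2 prenyl bromide (1-bromo-3-methylbut-2-ene)
Product: 3 4-bromo-2-(3-methylbut-2-en-1-yl)phenol
Conditions: NaH (1.05 equiv), toluene, 0 °C to rt
Reagents that add atoms: none
Why: The sodium phenoxide reacts as a tight ion pair in the non-polar solvent, so the ortho carbon attacks the primary carbon of the allylic bromide (phenoxide ortho C-alkylation), the para position being blocked by bromine.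

Step 2
Reactants: 3 4-bromo-2-(3-methylbut-2-en-1-yl)phenol
Product: 4 [4-bromo-2-(3-methylbut-2-en-1-yl)phenoxy]tri(propan-2-yl)silane
Conditions: TIPSCl, imidazole, DMF, rt to 40 °C
Reagents that add atoms: triisopropylsilyl chloride, CC(C)[Si](Cl)(C(C)C)C(C)C
Why: Silyl ether formation on a phenol; the bulky TIPS group is chosen because it should survive the basic epoxidation, the Heck coupling and LiHMDS and still leave with fluoride.

Step 3
Reactants: 4 [4-bromo-2-(3-methylbut-2-en-1-yl)phenoxy]tri(propan-2-yl)silane
Product: 5 {4-bromo-2-[((2R)-3,3-dimethyloxiran-2-yl)methyl]phenoxy}tri(propan-2-yl)silane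
Conditions: Shi ketone (D-fructose-derived, 30 mol %), Oxone (2KHSO5·KHSO4·K2SO4), K2CO3, n-Bu4NHSO4 (cat.), MeCN/CH2(OMe)2, aq. Na2B4O7–Na2EDTA buffer (pH 10.5), 0 °C
Reagents that add atoms: potassium peroxymonosulfate (active component of Oxone), [K+].[O-]S(=O)(=O)OO
Why: Shi asymmetric epoxidation: the chiral dioxirane formed from the ketone transfers oxygen to the electron-rich trisubstituted alkene through a spiro transition state, so the (R) configuration at the oxirane CH is set by reagent control while the aryl bromide and the silyl ether stay untouched.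

Step 4
Reactants: 6 2,4-dihydroxyphenylacetic acid; 7 isoprene (2-methylbuta-1,3-diene)
Product: 8 2-(7-hydroxy-2,2-dimethyl-3,4-dihydro-2H-chromen-6-yl)acetic acid
Conditions: Amberlyst 15 (sulfonic acid resin), THF/heptane, 60 °C, sealed vessel
Reagents that add atoms: none
Why: Acid-catalysed Friedel–Crafts prenylation at C5 of the resorcinol ring (para to the 2-OH, ortho to the 4-OH and less hindered than C3) is followed by Markovnikov hydroalkoxylation of the prenyl alkene by the 4-OH, which closes the 2,2-dimethylchroman ring.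

Step 5
Reactants: 8 2-(7-hydroxy-2,2-dimethyl-3,4-dihydro-2H-chromen-6-yl)acetic acid
Product: 10 2-[7-(tert-butyldimethylsilyloxy)-2,2-dimethyl-3,4-dihydro-2H-chromen-6-yl]acetic acid, via bis-silylated silyl ester 9 (not isolated)
Conditions: TBSCl (2.5 equiv), imidazole, DMF, rt; then AcOH/THF/H2O, rt
Reagents that add atoms: tert-butyldimethylsilyl chloride, CC(C)(C)[Si](C)(C)Cl
Why: Exhaustive silylation followed by selective hydrolysis of the far more labile silyl ester should leave only the aryl silyl ether, which prevents lactonisation of the ortho-hydroxyarylacetic acid in the following steps.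

Step 6
Reactants: 10 2-[7-(tert-butyldimethylsilyloxy)-2,2-dimethyl-3,4-dihydro-2H-chromen-6-yl]acetic acid; 11 methyl pyruvate (methyl 2-oxopropanoate)
Product: 13 methyl 2-({2-[7-(tert-butyldimethylsilyloxy)-2,2-dimethyl-3,4-dihydro-2H-chromen-6-yl]acetyl}oxy)prop-2-enoate, via arylacetyl chloride 12 (not isolated)
Conditions: (COCl)2, DMF (cat.), CH2Cl2, 0 °C, volatiles removed; then 11 (3 equiv), Et3N, DMAP (cat.), CH2Cl2, −20 to 0 °C
Reagents that add atoms: none
Why: O-Acylation of the amine-generated enolate of the α-keto ester by the acid chloride (enol ester formation from a pyruvate) should give the 2-acyloxyacrylate, the excess of pyruvate outrunning ketene dimerisation.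

Step 7
Reactants: 5 {4-bromo-2-[((2R)-3,3-dimethyloxiran-2-yl)methyl]phenoxy}tri(propan-2-yl)silane; 13 methyl 2-({2-[7-(tert-butyldimethylsilyloxy)-2,2-dimethyl-3,4-dihydro-2H-chromen-6-yl]acetyl}oxy)prop-2-enoate
Product: 14 methyl (2Z)-2-({2-[7-(tert-butyldimethylsilyloxy)-2,2-dimethyl-3,4-dihydro-2H-chromen-6-yl]acetyl}oxy)-3-{3-[((2R)-3,3-dimethyloxiran-2-yl)methyl]-4-(triisopropylsilyloxy)phenyl}prop-2-enoate
Conditions: Pd(P(t-Bu)3)2 (5 mol %), Cy2NMe (1.5 equiv), 13 (1.3 equiv), BHT (trace), 1,4-dioxane, 60 °C
Reagents that add atoms: none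
Why: Oxidative addition of zerovalent palladium into the C–Br bond of 5 is followed by syn-carbopalladation of the 1,1-disubstituted enol-ester alkene of 13, the aryl group going to the unsubstituted CH2 terminus, and by syn-β-hydride elimination, for which only the new benzylic hydrogens are available; the amine then regenerates the catalyst (Mizoroki–Heck reaction). The closest known reaction type is the Heck arylation of 2-acyloxy- and 2-acylaminoacrylates, which gives (Z)-trisubstituted products. No ring is closed and no stereocentre is created; the (R)-epoxide should be a spectator because a non-allylic oxirane does not ionise on zerovalent palladium and the hindered amine base is not nucleophilic. The Z geometry (aryl cis to the acyloxy oxygen, trans to CO2Me) is decided in the β-hydride elimination, whose favoured conformer keeps the aryl group away from the ester, and it is also the thermodynamically preferred isomer. The step needs regioselectivity, secured by the terminal CH2 and by the absence of any leaving group β to palladium (the acyloxy group is α), and chemoselectivity for C–Br over the enol ester and the silyl ethers, secured by the electron-rich bulky phosphine and nucleophile-free conditions.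

Step 8
Reactants: 14 methyl (2Z)-2-({2-[7-(tert-butyldimethylsilyloxy)-2,2-dimethyl-3,4-dihydro-2H-chromen-6-yl]acetyl}oxy)-3-{3-[((2R)-3,3-dimethyloxiran-2-yl)methyl]-4-(triisopropylsilyloxy)phenyl}prop-2-enoate
Product: 15 (5Z)-3-[7-(tert-butyldimethylsilyloxy)-2,2-dimethyl-3,4-dihydro-2H-chromen-6-yl]-5-({3-[((2R)-3,3-dimethyloxiran-2-yl)methyl]-4-(triisopropylsilyloxy)phenyl}methylidene)-4-hydroxyfuran-2(5H)-one
Conditions: LiHMDS (2.5 equiv), THF, −78 to 0 °C; then AcOH, −78 °C; cold pH 3–4 citrate work-up
Reagents that add atoms: none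
Why: Dieckmann (intramolecular Claisen) condensation: the enolate of the arylacetyl unit attacks the methyl ester in a 5-exo-trig closure and loss of methoxide gives the tetronate, driven by deprotonation of the acidic 4-hydroxyfuranone, while the non-nucleophilic base should leave epoxide, silyl ethers and the Z alkene unchanged.

Step 9
Reactants: 15 (5Z)-3-[7-(tert-butyldimethylsilyloxy)-2,2-dimethyl-3,4-dihydro-2H-chromen-6-yl]-5-({3-[((2R)-3,3-dimethyloxiran-2-yl)methyl]-4-(triisopropylsilyloxy)phenyl}methylidene)-4-hydroxyfuran-2(5H)-one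
Product: 16 (5Z)-5-({3-[((2R)-3,3-dimethyloxiran-2-yl)methyl]-4-hydroxyphenyl}methylidene)-4-hydroxy-3-(7-hydroxy-2,2-dimethyl-3,4-dihydro-2H-chromen-6-yl)furan-2(5H)-one (CNP0384423.1)
Conditions: n-Bu4NF (4 equiv), AcOH (4 equiv), THF, 0 °C; cold pH 5 NaH2PO4/Na2HPO4 work-up, reversed-phase purification at low temperature
Reagents that add atoms: none
Why: Fluoride-mediated desilylation cleaves both aryl silyl ethers, and the acetic acid buffer keeps each liberated phenol protonated so that no phenoxide can open the neighbouring epoxide.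

Compound list
1 | 4-bromophenol | Oc1ccc(Br)cc1 | starting material
2 | prenyl bromide (1-bromo-3-methylbut-2-ene) | CC(C)=CCBr | starting material
3 | 4-bromo-2-(3-methylbut-2-en-1-yl)phenol | CC(C)=CCc1cc(Br)ccc1O | intermediate
4 | [4-bromo-2-(3-methylbut-2-en-1-yl)phenoxy]tri(propan-2-yl)silane | CC(C)=CCc1cc(Br)ccc1O[Si](C(C)C)(C(C)C)C(C)C | intermediate
5 | {4-bromo-2-[((2R)-3,3-dimethyloxiran-2-yl)methyl]phenoxy}tri(propan-2-yl)silane | Brc1ccc(O[Si](C(C)C)(C(C)C)C(C)C)c(C[C@H]2OC2(C)C)c1 | intermediate
6 | 2,4-dihydroxyphenylacetic acid | OC(=O)Cc1ccc(O)cc1O | starting material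
7 | isoprene | C=CC(C)=C | starting material
8 | 2-(7-hydroxy-2,2-dimethyl-3,4-dihydro-2H-chromen-6-yl)acetic acid | CC1(C)CCc2cc(CC(=O)O)c(O)cc2O1 | intermediate
9 | tert-butyldimethylsilyl 2-[7-(tert-butyldimethylsilyloxy)-2,2-dimethyl-3,4-dihydro-2H-chromen-6-yl]acetate | CC1(C)CCc2cc(CC(=O)O[Si](C)(C)C(C)(C)C)c(O[Si](C)(C)C(C)(C)C)cc2O1 | intermediate (not isolated)
10 | 2-[7-(tert-butyldimethylsilyloxy)-2,2-dimethyl-3,4-dihydro-2H-chromen-6-yl]acetic acid | CC1(C)CCc2cc(CC(=O)O)c(O[Si](C)(C)C(C)(C)C)cc2O1 | intermediate
11 | methyl pyruvate | CC(=O)C(=O)OC | starting material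
12 | 2-[7-(tert-butyldimethylsilyloxy)-2,2-dimethyl-3,4-dihydro-2H-chromen-6-yl]acetyl chloride | CC1(C)CCc2cc(CC(=O)Cl)c(O[Si](C)(C)C(C)(C)C)cc2O1 | intermediate (not isolated)
13 | methyl 2-({2-[7-(tert-butyldimethylsilyloxy)-2,2-dimethyl-3,4-dihydro-2H-chromen-6-yl]acetyl}oxy)prop-2-enoate | C=C(OC(=O)Cc1cc2CCC(C)(C)Oc2cc1O[Si](C)(C)C(C)(C)C)C(=O)OC | intermediate
14 | methyl (2Z)-2-({2-[7-(tert-butyldimethylsilyloxy)-2,2-dimethyl-3,4-dihydro-2H-chromen-6-yl]acetyl}oxy)-3-{3-[((2R)-3,3-dimethyloxiran-2-yl)methyl]-4-(triisopropylsilyloxy)phenyl}prop-2-enoate | COC(=O)/C(OC(=O)Cc1cc2CCC(C)(C)Oc2cc1O[Si](C)(C)C(C)(C)C)=C/c1ccc(O[Si](C(C)C)(C(C)C)C(C)C)c(C[C@H]2OC2(C)C)c1 | intermediate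
15 | (5Z)-3-[7-(tert-butyldimethylsilyloxy)-2,2-dimethyl-3,4-dihydro-2H-chromen-6-yl]-5-({3-[((2R)-3,3-dimethyloxiran-2-yl)methyl]-4-(triisopropylsilyloxy)phenyl}methylidene)-4-hydroxyfuran-2(5H)-one | CC1(C)CCc2cc(C3=C(O)/C(=C/c4ccc(O[Si](C(C)C)(C(C)C)C(C)C)c(C[C@H]5OC5(C)C)c4)OC3=O)c(O[Si](C)(C)C(C)(C)C)cc2O1 | intermediate
16 | (5Z)-5-({3-[((2R)-3,3-dimethyloxiran-2-yl)methyl]-4-hydroxyphenyl}methylidene)-4-hydroxy-3-(7-hydroxy-2,2-dimethyl-3,4-dihydro-2H-chromen-6-yl)furan-2(5H)-one | CC1(C)CCc2cc(C3=C(O)/C(=C/c4ccc(O)c(C[C@H]5OC5(C)C)c4)OC3=O)c(O)cc2O1 | target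

Total step count: 9 steps.
Longest linear sequence: 6 steps (steps 4, 5, 6, 7, 8, 9; the branch through steps 1, 2, 3 is equally long).

Steps most likely to fail

Step 7. The oxidative addition into the electron-rich C–Br bond may be slow, so that the enol ester fragments (loss of an arylketene) or polymerises first, or the ammonium bromide formed may open the epoxide at the coupling temperature. The fallback sets out from 5, which is converted by Miyaura borylation (B2pin2, PdCl2(dppf), KOAc, 1,4-dioxane, 80 °C) into the aryl pinacol boronate {2-[((2R)-3,3-dimethyloxiran-2-yl)methyl]-4-(4,4,5,5-tetramethyl-1,3,2-dioxaborolan-2-yl)phenoxy}tri(propan-2-yl)silane F1. An oxidative boron-Heck coupling of this boronate with 13 (Pd(OAc)2, 2,9-dimethyl-1,10-phenanthroline, O2, N-methylmorpholine, MeCN, rt to 40 °C) transfers the aryl group to divalent palladium by transmetalation, needs little heating, forms no halide salt, makes the same CH–aryl bond and comes back to the route at 14.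

Step 9. The phenol freed next to the epoxide may attack it intramolecularly (5-exo opening to a dihydrobenzofuran carbinol) during desilylation or work-up. The fallback sets out from 15. Desilylation is run in the presence of an acylating agent (CsF, Ac2O, DMF, 0 °C), so that each phenoxide is trapped as it forms and the 4-hydroxy group is acetylated as well, giving the triacetate (5Z)-4-acetoxy-3-(7-acetoxy-2,2-dimethyl-3,4-dihydro-2H-chromen-6-yl)-5-({4-acetoxy-3-[((2R)-3,3-dimethyloxiran-2-yl)methyl]phenyl}methylidene)furan-2(5H)-one F2. The acetates are then removed enzymatically at pH 7 (Candida antarctica lipase B or pig-liver esterase, phosphate buffer/t-BuOMe, rt), conditions under which neither phenoxide, fluoride nor acid is present, and the sequence comes back to the route at 16.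

Step 6. The arylacetyl chloride may go over to the ketene and dimerise, and the pyruvate may undergo aldol self-condensation or C-acylation instead of O-acylation. The fallback sets out from 10. Steglich esterification with racemic methyl 3-chloro-2-hydroxypropanoate (EDC·HCl, DMAP, CH2Cl2, 0 °C) should give methyl 3-chloro-2-({2-[7-(tert-butyldimethylsilyloxy)-2,2-dimethyl-3,4-dihydro-2H-chromen-6-yl]acetyl}oxy)propanoate F3, a racemate whose stereocentre is lost in the next operation. Base-induced dehydrochlorination (Et3N, CH2Cl2, 0 °C to rt) of this ester then forms the acrylate double bond and comes back to the route at 13.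

Further compounds
F1 | step 7 | {2-[((2R)-3,3-dimethyloxiran-2-yl)methyl]-4-(4,4,5,5-tetramethyl-1,3,2-dioxaborolan-2-yl)phenoxy}tri(propan-2-yl)silane | CC1(C)OB(OC1(C)C)c1ccc(O[Si](C(C)C)(C(C)C)C(C)C)c(C[C@H]2OC2(C)C)c1
F2 | step 9 | (5Z)-4-acetoxy-3-(7-acetoxy-2,2-dimethyl-3,4-dihydro-2H-chromen-6-yl)-5-({4-acetoxy-3-[((2R)-3,3-dimethyloxiran-2-yl)methyl]phenyl}methylidene)furan-2(5H)-one | CC(=O)Oc1cc2OC(C)(C)CCc2cc1C1=C(OC(C)=O)/C(=C/c2ccc(OC(C)=O)c(C[C@H]3OC3(C)C)c2)OC1=O
F3 | step 6 | methyl 3-chloro-2-({2-[7-(tert-butyldimethylsilyloxy)-2,2-dimethyl-3,4-dihydro-2H-chromen-6-yl]acetyl}oxy)propanoate (racemic) | COC(=O)C(CCl)OC(=O)Cc1cc2CCC(C)(C)Oc2cc1O[Si](C)(C)C(C)(C)C
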